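## Analysis of the target

Target 24 is an achiral chain of three heteroaromatic rings joined by two aryl–aryl bonds. A 1H-indole carries an oxazole at C3 (through oxazole C5), and the oxazole carries a 1H-pyrrol-2-yl group at its C2. There is no stereocentre, so the whole problem is one of regiochemistry. The benzene ring of the indole bears methoxy at C4 and bromine at C6, with hydrogen at C5 and C7; with the two ring-fusion atoms this is a 1,2,3,5-tetrasubstituted arene whose C4 methoxy group is peri to the C3 heteroaryl group. This pattern is not accessible by electrophilic substitution of an indole. The second bromine sits on C5 of the pyrrole, an electron-rich ring sensitive to acid, light and oxidants, and both N–H groups are free. The two C–Br bonds must therefore survive, or be introduced after, every metal-mediated step, and the oxazole C4–H must stay untouched. The strategy rests on the indole C5–C6 bond: C6 bears bromine and C5 hydrogen, so the bond can be made from a dibromomethylene carbon (future C6) and the methylene of a 1-methoxyvinyl group (future C5, its oxygenated carbon becoming C4), held on C2 and C3 of a pyrrole whose C2=C3 bond becomes the C7a–C3a ring fusion.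

## Retrosynthetic reasoning

The last bond cut is the indole N–S bond of 23. The sulfonyl group is kept to the end because it keeps the indole nucleus inert while the pyrrole is brominated. Its removal by alkoxide gives 24 and touches neither bromine.

The pyrrole C5–Br bond of 23 is cut next, leading to 22. Placing this bromine after every palladium-mediated step and after the thermal step means no labile bromopyrrole has to survive them. The forward reaction must halogenate only the free pyrrole, the most nucleophilic ring of 22, at its open α-position.

22 is traced to its N-carbamate 21. The carbamate serves the fragment chemistry: it makes bromopyrrole 13 isolable and removes the acidic N–H from the zincation that leads to 17. Its removal directly follows the key step, so that material that lost the group on heating converges on 22.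

The central cut is the indole C5–C6 bond of 21. Adding back the elements lost in a dehydrobromination gives dihydroindole 20, and retro-electrocyclic opening of 20 gives triene 19, a pyrrole with a 2,2-dibromovinyl group at C2 and a 1-methoxyvinyl group at C3. This cut is preferred over a cut in the five-membered ring or at a biaryl bond because it alone creates the benzene ring with methoxy, bromine and both hydrogens already placed, starting from a heterocycle that is easy to substitute. In the forward direction, heat must close the triene and a base must take up the acid.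

The dibromoalkene of 19 is cut at its C=C bond to aldehyde 18. It is introduced last before the key step because a 1,1-dibromoalkene would not survive zerovalent palladium. The forward olefination must spare the acid-labile enol ether.

18 is divided at the bond between pyrrole C4 and oxazole C5 into bromide 10 and bis-heteroaryl 16, joined through zinc reagent 17. This is the most convergent cut, and C5–H is the only acidic C–H of 16 once oxazole C2 is substituted. The coupling must tolerate the aldehyde and the enol ether.

16 is divided at the oxazole C2–pyrrole C2 bond into bromopyrrole 13 and oxazole 14, joined through zinc reagent 15. 13 comes from pyrrole 11 through the unstable bromide 12. Both halves are then one or two steps from commercial materials.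

10 is divided at the bond between pyrrole C3 and the vinyl carbon into dibromide 6 and stannane 9, which comes from 7 through 8. The two bromines of 6 differ electronically: the C3 bromine is the β-halogen of an enal, the C4 bromine is not conjugated to the formyl group. The forward coupling must use that difference.

6 goes back by N-sulfonylation to 5, by formylation to 3 (through 4), by N-desilylation to 2 and by double bromination to 1. Formylating the symmetrical dibromide 3 is the reason for this order: both α-positions are equivalent, so the aldehyde can only end up next to a bromine.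

## Alternatives that were turned down

Alternative 1: The oxazole is disconnected at O1–C2 and C4–C5, giving indole aldehyde A2 (6-bromo-4-methoxy-1-tosylindole-3-carbaldehyde) and thioimidate A3 (methyl 5-bromo-1-tosyl-N-(tosylmethyl)pyrrole-2-carbimidothioate). In the forward direction the carbanion between sulfonyl and nitrogen in A3 adds to the formyl group of A2, the alkoxide closes onto the imidate carbon, and loss of the thiolate and then the sulfinate leaving group aromatises the ring to the doubly N-sulfonylated product A1.
- For: it is highly convergent, the azole-forming reaction type is known, and both bromines are in place before the union. No late bromination and no cross-coupling next to C–Br bonds is needed, and A1 is one deprotection from 24. On convergence and on steps after the key event it is stronger than the chosen route.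
- Against: the hard part of the molecule is bought, not solved. The 4-methoxy-6-bromo pattern of A2 must come from a separately built tetrasubstituted benzene through a benzene-based indole synthesis. The formyl carbon of A2 is a vinylogous formamide carbon shielded by the peri methoxy group, so addition of a hindered, stabilised carbanion should be slow, while the anion of A3 can attack its own imidate carbon. A3 needs amide formation, N-sulfonylmethylation, thionation and S-methylation, and its bromine must be placed on a 2-carbonyl pyrrole, where C4 competes more than in 22.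
- In its place the chosen strategy offers a benzene ring whose substitution pattern is generated by the ring construction itself from the symmetrical dibromide 2, with every coupling partner one or two steps from commercial material.

Alternative 2: The benzene ring is cut at C3a–C4, C4–C5 and C6–C7, giving pyrrolyl diazoketone A5 and siloxyalkyne A6. Irradiation of A5 triggers a Wolff rearrangement to a pyrrolylketene, which adds to A6 in a [2+2] sense. On heating, the cyclobutenone opens to a dienylketene that closes onto pyrrole C3 by six-electron electrocyclisation and tautomerises to phenol A4 (Danheiser benzannulation).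
- For: the reaction class is established for heteroaryl ketenes, three bonds and the whole carbocycle form in one operation with full regiocontrol, and the C4 oxygen appears as a free phenol ready for methylation. In precedent it is clearly stronger than the chosen key step.
- Against: C6 emerges as a silyl ether, not a bromide. Methylation, desilylation, sulfonate activation and a metal-mediated exchange of the C–O bond for a C–Br bond must follow, the last in the presence of the bromopyrrole C–Br bond of A4, which would compete for the metal. The bromopyrrole and the diazo group would also have to survive ultraviolet light together. A5 requires a diazo homologation on the fully elaborated tris-heteroaryl acid derivative.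
- In its place the chosen route sets bromine at C6 and methoxy at C4 in the ring-forming event, so nothing on the benzene ring is interconverted afterwards. It pays for this with an unprecedented step.

Alternative 3: The five-membered ring of the indole is cut at C3–C3a and N1–C2, giving iodoanilide A8 (tert-butyl N-(5-bromo-2-iodo-3-methoxyphenyl)carbamate) and chloroketone A9 (1-[2-(5-bromo-1-tosylpyrrol-2-yl)oxazol-5-yl]-2-chloroethanone). After N–H deprotonation and iodine–magnesium exchange of A8, the aryl carbanion adds to the carbonyl of A9, the carbamate nitrogen displaces chloride, and acid dehydration of the 3-hydroxyindoline gives A7.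
- For: it is convergent, forms two bonds in one flask, the exchange distinguishes iodine from bromine, both bromines are present beforehand, and the two N-protecting groups of A7 come off under mild conditions. In convergence it matches Alternative 1 and exceeds the chosen route.
- Against: the arylmagnesium centre lies between the methoxy group and the metalated carbamate and must attack a ketone whose α-protons are acidified by chlorine and the acyl-oxazole. Enolisation should compete, as should epoxide formation from the chlorohydrin alkoxide after addition. A8 needs regiocontrolled iodination between two donor groups of a bromoarene, where directed metalation risks aryne formation or halogen migration. A9 requires C5 acylation of the oxazole next to a bromopyrrole.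
- In its place the chosen route starts from a pyrrole in which the crowded C3–C3a bond already exists, and forms only the unhindered C5–C6 bond in the ring-closing step.

Key step: step 11

Assumption: TMPZnCl·LiCl (solution in THF) and (dibromomethyl)triphenylphosphonium bromide are used as purchased reagents; the phosphonium salt is otherwise available from CBr4 and PPh3.

## Route

Step 1
Reactants: 1 1-(triisopropylsilyl)pyrrole
Product: 2 3,4-dibromo-1-(triisopropylsilyl)pyrrole
Conditions: NBS (2.05 equiv), THF, −78 °C to rt
Reagents that add atoms: N-bromosuccinimide, O=C1CCC(=O)N1Br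
Why: Electrophilic aromatic bromination; the bulky N-silyl group shields both α-positions, so the two bromines should enter at C3 and C4.

Step 2
Reactants: 2 3,4-dibromo-1-(triisopropylsilyl)pyrrole
Product: 3 3,4-dibromo-1H-pyrrole
Conditions: Bu4NF, THF, 0 °C; crude product used at once
Reagents that add atoms: none
Why: Fluoride-induced cleavage of the N–Si bond, which leaves the C–Br bonds alone; the labile N–H pyrrole is not stored.

Step 3
Reactants: 3 3,4-dibromo-1H-pyrrole
Product: 5 3,4-dibromo-1H-pyrrole-2-carbaldehyde, via iminium chloride 4 (not isolated)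
Conditions: POCl3, DMF, ClCH2CH2Cl, 0 to 60 °C; then aq. NaOAc, 60 °C
Reagents that add atoms: N,N-dimethylformamide, CN(C)C=O; water, O
Why: Vilsmeier–Haack formylation; C2 and C5 of 3 are equivalent by symmetry, so only one aldehyde can form, and the deactivating iminium group stops a second attack.

Step 4
Reactants: 5 3,4-dibromo-1H-pyrrole-2-carbaldehyde
Product: 6 3,4-dibromo-1-tosylpyrrole-2-carbaldehyde
Conditions: NaH, THF, 0 °C; TsCl, 0 °C to rt
Reagents that add atoms: p-toluenesulfonyl chloride, Cc1ccc(cc1)S(Cl)(=O)=O
Why: N-sulfonylation of the acidic acylpyrrole N–H through its sodium salt; the tosyl group protects nitrogen in the metal-mediated steps, activates the aldehyde for olefination and later lowers the aromatic stabilisation that the key step must give up.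

Step 5
Reactants: 7 methyl vinyl ether
Product: 9 tributyl(1-methoxyvinyl)stannane, via 1-methoxyvinyllithium 8 (not isolated)
Conditions: t-BuLi, THF, −78 to 0 °C; Bu3SnCl, −78 °C to rt
Reagents that add atoms: tributyltin chloride, CCCC[Sn](Cl)(CCCC)CCCC
Why: α-Lithiation of the enol ether followed by stannylation of the vinyl anion, a standard entry to α-alkoxyvinyl stannanes.

Step 6
Reactants: 6 3,4-dibromo-1-tosylpyrrole-2-carbaldehyde; 9 tributyl(1-methoxyvinyl)stannane
Product: 10 4-bromo-3-(1-methoxyvinyl)-1-tosylpyrrole-2-carbaldehyde
Conditions: 9 (1.05 equiv), Pd(PPh3)4 (5 mol%), CuI (10 mol%), toluene, 80 °C; Et3N-deactivated silica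
Reagents that add atoms: none
Why: Site-selective Stille coupling; oxidative addition should be faster at C3–Br, the β-position of a β-bromo enal conjugated to the formyl group, than at the non-conjugated C4–Br. One equivalent of stannane and a moderate temperature should keep the second bromide.

Step 7
Reactants: 11 1H-pyrrole
Product: 13 tert-butyl 2-bromopyrrole-1-carboxylate, via 2-bromo-1H-pyrrole 12 (not isolated)
Conditions: DBDMH (0.5 equiv), THF, −78 °C; then Boc2O, Et3N, DMAP (cat.), −78 °C to rt
Reagents that add atoms: 1,3-dibromo-5,5-dimethylhydantoin, CC1(C)N(Br)C(=O)N(Br)C1=O; di-tert-butyl dicarbonate, CC(C)(C)OC(=O)OC(=O)OC(C)(C)C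
Why: Electrophilic α-bromination of pyrrole at low temperature, then N-acylation in the same flask, which traps the unstable 2-bromopyrrole as its storable carbamate.

Step 8
Reactants: 14 oxazole; 13 tert-butyl 2-bromopyrrole-1-carboxylate
Product: 16 tert-butyl 2-(oxazol-2-yl)pyrrole-1-carboxylate, via oxazol-2-ylzinc chloride 15 (not isolated)
Conditions: 14 (1.5 equiv), TMPZnCl·LiCl (1.4 equiv), THF, 0 to 25 °C; then 13, Pd(PPh3)4 (5 mol%), 50 °C
Reagents that add atoms: none
Why: Direct zincation at C2, the most acidic C–H of oxazole, gives a C–Zn species that does not open to the isocyano enolate as the lithium compound does; Negishi coupling with the heteroaryl bromide follows.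

Step 9
Reactants: 16 tert-butyl 2-(oxazol-2-yl)pyrrole-1-carboxylate; 10 4-bromo-3-(1-methoxyvinyl)-1-tosylpyrrole-2-carbaldehyde
Product: 18 tert-butyl 2-[5-[5-formyl-4-(1-methoxyvinyl)-1-tosylpyrrol-3-yl]oxazol-2-yl]pyrrole-1-carboxylate, via oxazol-5-ylzinc chloride 17 (not isolated)
Conditions: 16 (1.4 equiv), TMPZnCl·LiCl (1.3 equiv), THF, 25 °C; then 10, Pd2(dba)3 (2.5 mol%), XPhos (10 mol%), 55 °C; aq. NaHCO3 work-up
Reagents that add atoms: none
Why: With C2 blocked, oxazole C5–H is the most acidic C–H of 16, and the mild zinc amide should be too weak to metalate the pyrrole and should leave the carbamate intact. Negishi coupling with a bulky biarylphosphine then engages the remaining electron-rich C4–Br, and the organozinc tolerates the aldehyde.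

Step 10
Reactants: 18 tert-butyl 2-[5-[5-formyl-4-(1-methoxyvinyl)-1-tosylpyrrol-3-yl]oxazol-2-yl]pyrrole-1-carboxylate
Product: 19 tert-butyl 2-[5-[5-(2,2-dibromovinyl)-4-(1-methoxyvinyl)-1-tosylpyrrol-3-yl]oxazol-2-yl]pyrrole-1-carboxylate
Conditions: [Ph3PCHBr2]Br (2.0 equiv), KOtBu (1.9 equiv), THF, 0 °C to rt; then 18, 0 °C to rt; Et3N-deactivated silica
Reagents that add atoms: (dibromomethyl)triphenylphosphonium bromide, BrC(Br)[P+](c1ccccc1)(c1ccccc1)c1ccccc1.[Br-]
Why: Ramirez dibromo-olefination (Wittig type) with the preformed ylide under non-acidic conditions, which avoids the phosphorus–bromine electrophiles and acid of the CBr4/PPh3 variant that would cleave the enol ether. The slight deficit of base leaves no free alkoxide to attack the N-sulfonyl group.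

Step 11
Reactants: 19 tert-butyl 2-[5-[5-(2,2-dibromovinyl)-4-(1-methoxyvinyl)-1-tosylpyrrol-3-yl]oxazol-2-yl]pyrrole-1-carboxylate
Product: 21 tert-butyl 2-[5-(6-bromo-4-methoxy-1-tosylindol-3-yl)oxazol-2-yl]pyrrole-1-carboxylate, via 6,6-dibromo-5,6-dihydroindole 20 (not isolated)
Conditions: K2CO3 (powdered, 3 equiv), BHT (5 mol%), degassed 1,2-dichlorobenzene, 150 °C, sealed tube, dark
Reagents that add atoms: none
Why: Proposed new method: in the s-cis,s-cis conformer of 19 the triene CH2=C(OMe)–C3=C2–CH=CBr2 should close by a thermal disrotatory six-electron electrocyclisation that joins the enol ether methylene to the dibromomethylene carbon (indole C5–C6) and gives 20, in which the pyrrole is dearomatised for a moment. In 20 the only sp3 carbon with a leaving group, C6, lies next to the C5 methylene, so ionisation of one C–Br bond, helped by the C7=C7a–N enamine system, and loss of a C5 proton create the benzene ring and restore the pyrrole in one irreversible event, with K2CO3 taking up the acid. The closest known reaction type is the thermal electrocyclisation of 2,3-divinylpyrroles and 2,3-divinylindoles followed by dehydrogenation or loss of a leaving group; a dibromomethylene terminus that is both leaving group and source of the retained halogen has not been shown. The six-membered ring is closed in the disrotatory 6π mode; no stereocentre is formed and alkene geometry cannot matter because both terminal substituents are bromine. The positions of methoxy (C4), bromine (C6) and hydrogen (C5, C7) follow from the connectivity of the triene alone. Dehydrobromination is preferred over loss of the methoxy group because the methoxy-bearing carbon stays sp2 in 20, and the N-tosyl group lowers the aromatic stabilisation that the closure must give up. A weak insoluble base is used because amidine or alkoxide bases would turn the dibromoalkene into a bromoalkyne and amine hydrobromides would cleave the enol ether; the second conceivable triene, through oxazole C4=C5, has no leaving group and can only revert. Partial thermal loss of the carbamate is harmless because step 12 removes it anyway.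

Step 12
Reactants: 21 tert-butyl 2-[5-(6-bromo-4-methoxy-1-tosylindol-3-yl)oxazol-2-yl]pyrrole-1-carboxylate
Product: 22 6-bromo-4-methoxy-3-[2-(1H-pyrrol-2-yl)oxazol-5-yl]-1-tosylindole
Conditions: TFA, CH2Cl2, 0 °C to rt
Reagents that add atoms: none
Why: Acidolysis of the tert-butyl carbamate; the enol ether no longer exists after step 11, so acid is tolerated, and any material that lost the carbamate on heating ends up as the same compound.

Step 13
Reactants: 22 6-bromo-4-methoxy-3-[2-(1H-pyrrol-2-yl)oxazol-5-yl]-1-tosylindole
Product: 23 6-bromo-3-[2-(5-bromo-1H-pyrrol-2-yl)oxazol-5-yl]-4-methoxy-1-tosylindole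
Conditions: NBS (1.0 equiv), THF, −78 °C
Reagents that add atoms: N-bromosuccinimide, O=C1CCC(=O)N1Br
Why: Electrophilic aromatic bromination; the free pyrrole is far more nucleophilic than the N-sulfonyl indole, the oxazole and the bromoanisole ring, and its open α-position C5 should be favoured kinetically at low temperature with one equivalent of reagent.

Step 14
Reactants: 23 6-bromo-3-[2-(5-bromo-1H-pyrrol-2-yl)oxazol-5-yl]-4-methoxy-1-tosylindole
Product: 24 6-bromo-3-[2-(5-bromo-1H-pyrrol-2-yl)oxazol-5-yl]-4-methoxy-1H-indole
Conditions: Cs2CO3 (3 equiv), THF/MeOH, 45 °C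
Reagents that add atoms: none
Why: Nucleophilic cleavage of the sulfonamide N–S bond by methoxide, with the indolide as leaving group; the aryl and pyrrolyl bromides and the oxazole are inert, and excess methoxide consumes the sulfonate ester.

## Compound list

1 | 1-(triisopropylsilyl)pyrrole | CC(C)[Si](C(C)C)(C(C)C)n1cccc1 | starting material
2 | 3,4-dibromo-1-(triisopropylsilyl)pyrrole | CC(C)[Si](C(C)C)(C(C)C)n1cc(Br)c(Br)c1 | intermediate
3 | 3,4-dibromo-1H-pyrrole | Brc1c[nH]cc1Br | intermediate
4 | [(3,4-dibromo-1H-pyrrol-2-yl)methylene]dimethyliminium chloride | C[N+](C)=Cc1[nH]cc(Br)c1Br.[Cl-] | intermediate (not isolated)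
5 | 3,4-dibromo-1H-pyrrole-2-carbaldehyde | O=Cc1[nH]cc(Br)c1Br | intermediate
6 | 3,4-dibromo-1-tosylpyrrole-2-carbaldehyde | Cc1ccc(cc1)S(=O)(=O)n1cc(Br)c(Br)c1C=O | intermediate
7 | methyl vinyl ether | C=COC | starting material
8 | 1-methoxyvinyllithium | [Li]C(=C)OC | intermediate (not isolated)
9 | tributyl(1-methoxyvinyl)stannane | CCCC[Sn](CCCC)(CCCC)C(=C)OC | intermediate
10 | 4-bromo-3-(1-methoxyvinyl)-1-tosylpyrrole-2-carbaldehyde | COC(=C)c1c(Br)cn(S(=O)(=O)c2ccc(C)cc2)c1C=O | intermediate
11 | 1H-pyrrole | c1cc[nH]c1 | starting material
12 | 2-bromo-1H-pyrrole | Brc1ccc[nH]1 | intermediate (not isolated)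
13 | tert-butyl 2-bromopyrrole-1-carboxylate | CC(C)(C)OC(=O)n1cccc1Br | intermediate
14 | oxazole | c1cocn1 | starting material
15 | oxazol-2-ylzinc chloride | Cl[Zn]c1ncco1 | intermediate (not isolated)
16 | tert-butyl 2-(oxazol-2-yl)pyrrole-1-carboxylate | CC(C)(C)OC(=O)n1cccc1-c1ncco1 | intermediate
17 | [2-(1-tert-butoxycarbonylpyrrol-2-yl)oxazol-5-yl]zinc chloride | CC(C)(C)OC(=O)n1cccc1-c1ncc([Zn]Cl)o1 | intermediate (not isolated)
18 | tert-butyl 2-[5-[5-formyl-4-(1-methoxyvinyl)-1-tosylpyrrol-3-yl]oxazol-2-yl]pyrrole-1-carboxylate | COC(=C)c1c(C=O)n(S(=O)(=O)c2ccc(C)cc2)cc1-c1cnc(-c2cccn2C(=O)OC(C)(C)C)o1 | intermediate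
19 | tert-butyl 2-[5-[5-(2,2-dibromovinyl)-4-(1-methoxyvinyl)-1-tosylpyrrol-3-yl]oxazol-2-yl]pyrrole-1-carboxylate | COC(=C)c1c(C=C(Br)Br)n(S(=O)(=O)c2ccc(C)cc2)cc1-c1cnc(-c2cccn2C(=O)OC(C)(C)C)o1 | intermediate
20 | tert-butyl 2-[5-(6,6-dibromo-4-methoxy-1-tosyl-5,6-dihydroindol-3-yl)oxazol-2-yl]pyrrole-1-carboxylate | COC1=C2C(-c3cnc(-c4cccn4C(=O)OC(C)(C)C)o3)=CN(S(=O)(=O)c3ccc(C)cc3)C2=CC(Br)(Br)C1 | intermediate (not isolated)
21 | tert-butyl 2-[5-(6-bromo-4-methoxy-1-tosylindol-3-yl)oxazol-2-yl]pyrrole-1-carboxylate | COc1cc(Br)cc2c1c(-c1cnc(-c3cccn3C(=O)OC(C)(C)C)o1)cn2S(=O)(=O)c1ccc(C)cc1 | intermediate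
22 | 6-bromo-4-methoxy-3-[2-(1H-pyrrol-2-yl)oxazol-5-yl]-1-tosylindole | COc1cc(Br)cc2c1c(-c1cnc(-c3ccc[nH]3)o1)cn2S(=O)(=O)c1ccc(C)cc1 | intermediate
23 | 6-bromo-3-[2-(5-bromo-1H-pyrrol-2-yl)oxazol-5-yl]-4-methoxy-1-tosylindole | COc1cc(Br)cc2c1c(-c1cnc(-c3ccc(Br)[nH]3)o1)cn2S(=O)(=O)c1ccc(C)cc1 | intermediate
24 | 6-bromo-3-[2-(5-bromo-1H-pyrrol-2-yl)oxazol-5-yl]-4-methoxy-1H-indole | COc1cc(Br)cc2[nH]cc(-c3cnc(-c4ccc(Br)[nH]4)o3)c12 | target

## Step count and least certain steps

Total: 14 steps. Longest linear sequence: 11 steps (1, 2, 3, 4, 6, 9, 10, 11, 12, 13, 14). Step 5 and steps 7–8 are side branches.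

Step 11 (key step, the one carrying the new-method label). The most likely failure is that ring closure does not compete with decomposition. The bromine that must rotate inward raises the barrier, and the closure costs the aromaticity of the pyrrole, so 20 may form only in a small stationary amount. At the temperature needed, dehydrobromination of the dibromoalkene to a bromoalkyne, cleavage of the enol ether or loss of the sulfonyl group could overtake it. The fallback uses known reaction types and sets out from 18:
- A boron–Wittig olefination of 18 with lithiated bis(pinacolboryl)methane (from the diborylmethane and LiTMP, THF, −78 °C) should give the (E)-alkenylboronate tert-butyl 2-[5-[4-(1-methoxyvinyl)-5-[(E)-2-(4,4,5,5-tetramethyl-1,3,2-dioxaborolan-2-yl)vinyl]-1-tosylpyrrol-3-yl]oxazol-2-yl]pyrrole-1-carboxylate F1. Its outward boron substituent does not hinder closure.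
- Heating F1 in xylene should give the dihydroindole tert-butyl 2-[5-[4-methoxy-6-(4,4,5,5-tetramethyl-1,3,2-dioxaborolan-2-yl)-1-tosyl-5,6-dihydroindol-3-yl]oxazol-2-yl]pyrrole-1-carboxylate F2 by the known divinylpyrrole electrocyclisation.
- Dehydrogenation of F2 with DDQ in the same flask should give the arylboronate tert-butyl 2-[5-[4-methoxy-6-(4,4,5,5-tetramethyl-1,3,2-dioxaborolan-2-yl)-1-tosylindol-3-yl]oxazol-2-yl]pyrrole-1-carboxylate F3.
- Bromodeboronation of F3 with CuBr2 in aqueous methanol at 80 °C returns to the route at 21.

Step 6. Poor site selectivity in the oxidative addition, or a second coupling at C4, would give regioisomeric or doubly vinylated material, because the electronic bias between the two bromides is the only control element. The fallback replaces the electronic bias by a difference in halogen and sets out from 2: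
- Single bromine–lithium exchange of 2 (n-BuLi, THF, −78 °C) and quenching with I2 should give 3-bromo-4-iodo-1-(triisopropylsilyl)pyrrole F4.
- Bu4NF should give 3-bromo-4-iodo-1H-pyrrole F5.
- Formylation as in step 3 attacks both α-positions; 4-bromo-3-iodo-1H-pyrrole-2-carbaldehyde F6 is separated by chromatography from its isomer 3-bromo-4-iodo-1H-pyrrole-2-carbaldehyde F7.
- Tosylation as in step 4 should give 4-bromo-3-iodo-1-tosylpyrrole-2-carbaldehyde F8.
- Stille coupling of F8 with 9 at the C–I bond, which is favoured by both halogen and position, comes back to the route at 10.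

Step 9. Zincation could be incomplete or misdirected to the pyrrole C–H next to the carbamate, and oxidative addition at the hindered, electron-rich C4–Br could be slow, so that protodezincation and homocoupling take over. The fallback attaches the oxazole first and the pyrrole second, and sets out from 10:
- Suzuki–Miyaura coupling of 10 with commercial 5-(4,4,5,5-tetramethyl-1,3,2-dioxaborolan-2-yl)-2-(triisopropylsilyl)oxazole (Pd(dppf)Cl2, K3PO4, dioxane, 80 °C) should give 3-(1-methoxyvinyl)-1-tosyl-4-[2-(triisopropylsilyl)oxazol-5-yl]pyrrole-2-carbaldehyde F9.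
- Desilylation with Bu4NF buffered by AcOH at 0 °C should give 3-(1-methoxyvinyl)-4-(oxazol-5-yl)-1-tosylpyrrole-2-carbaldehyde F10.
- Zincation of the now most acidic oxazole C2–H with TMPZnCl·LiCl should give the zinc reagent [5-[5-formyl-4-(1-methoxyvinyl)-1-tosylpyrrol-3-yl]oxazol-2-yl]zinc chloride F11.
- Negishi coupling of F11 with 13 comes back to the route at 18.

Step 10. Hydrolysis or bromination of the enol ether by adventitious acid or electrophilic bromine, or attack of residual alkoxide on the N-sulfonyl group of the electron-poor pyrrole, could erode the material. The fallback carries the sensitive group as a ketone through the olefination and sets out from 18: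
- Mild aqueous acid (oxalic acid, wet THF, 0 °C) should hydrolyse the enol ether to the ketone tert-butyl 2-[5-(4-acetyl-5-formyl-1-tosylpyrrol-3-yl)oxazol-2-yl]pyrrole-1-carboxylate F12.
- The classical CBr4/PPh3 olefination, which is selective for the aldehyde over the aryl ketone, should give tert-butyl 2-[5-[4-acetyl-5-(2,2-dibromovinyl)-1-tosylpyrrol-3-yl]oxazol-2-yl]pyrrole-1-carboxylate F13.
- Kinetic enolisation with KHMDS (1.0 equiv, THF/DMPU, −78 °C) and O-methylation with dimethyl sulfate comes back to the route at 19.

Step 13. Attack at C4 of the pyrrole, which the electron-withdrawing oxazolyl group favours relative to C5, or a second bromination, could give isomer mixtures. The fallback brominates before the carbamate is removed and sets out from 21. In 21 the N-carbamate twists the oxazole out of conjugation and moderates the reactivity of the ring, so NBS (THF, −78 to 0 °C) should give tert-butyl 2-bromo-5-[5-(6-bromo-4-methoxy-1-tosylindol-3-yl)oxazol-2-yl]pyrrole-1-carboxylate F14. Treating F14 with Cs2CO3 in THF/MeOH cleaves both the carbamate and the sulfonamide and arrives at 24.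

## Further compounds

F1 | step 11 | tert-butyl 2-[5-[4-(1-methoxyvinyl)-5-[(E)-2-(4,4,5,5-tetramethyl-1,3,2-dioxaborolan-2-yl)vinyl]-1-tosylpyrrol-3-yl]oxazol-2-yl]pyrrole-1-carboxylate | COC(=C)c1c(/C=C/B2OC(C)(C)C(C)(C)O2)n(S(=O)(=O)c2ccc(C)cc2)cc1-c1cnc(-c2cccn2C(=O)OC(C)(C)C)o1
F2 | step 11 | tert-butyl 2-[5-[4-methoxy-6-(4,4,5,5-tetramethyl-1,3,2-dioxaborolan-2-yl)-1-tosyl-5,6-dihydroindol-3-yl]oxazol-2-yl]pyrrole-1-carboxylate (racemic) | COC1=C2C(-c3cnc(-c4cccn4C(=O)OC(C)(C)C)o3)=CN(S(=O)(=O)c3ccc(C)cc3)C2=CC(B2OC(C)(C)C(C)(C)O2)C1
F3 | step 11 | tert-butyl 2-[5-[4-methoxy-6-(4,4,5,5-tetramethyl-1,3,2-dioxaborolan-2-yl)-1-tosylindol-3-yl]oxazol-2-yl]pyrrole-1-carboxylate | COc1cc(B2OC(C)(C)C(C)(C)O2)cc2c1c(-c1cnc(-c3cccn3C(=O)OC(C)(C)C)o1)cn2S(=O)(=O)c1ccc(C)cc1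
F4 | step 6 | 3-bromo-4-iodo-1-(triisopropylsilyl)pyrrole | CC(C)[Si](C(C)C)(C(C)C)n1cc(Br)c(I)c1
F5 | step 6 | 3-bromo-4-iodo-1H-pyrrole | Brc1c[nH]cc1I
F6 | step 6 | 4-bromo-3-iodo-1H-pyrrole-2-carbaldehyde | O=Cc1[nH]cc(Br)c1I
F7 | step 6 | 3-bromo-4-iodo-1H-pyrrole-2-carbaldehyde | O=Cc1[nH]cc(I)c1Br
F8 | step 6 | 4-bromo-3-iodo-1-tosylpyrrole-2-carbaldehyde | Cc1ccc(cc1)S(=O)(=O)n1cc(Br)c(I)c1C=O
F9 | step 9 | 3-(1-methoxyvinyl)-1-tosyl-4-[2-(triisopropylsilyl)oxazol-5-yl]pyrrole-2-carbaldehyde | COC(=C)c1c(C=O)n(S(=O)(=O)c2ccc(C)cc2)cc1-c1cnc([Si](C(C)C)(C(C)C)C(C)C)o1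
F10 | step 9 | 3-(1-methoxyvinyl)-4-(oxazol-5-yl)-1-tosylpyrrole-2-carbaldehyde | COC(=C)c1c(C=O)n(S(=O)(=O)c2ccc(C)cc2)cc1-c1cnco1
F11 | step 9 | [5-[5-formyl-4-(1-methoxyvinyl)-1-tosylpyrrol-3-yl]oxazol-2-yl]zinc chloride | COC(=C)c1c(C=O)n(S(=O)(=O)c2ccc(C)cc2)cc1-c1cnc([Zn]Cl)o1
F12 | step 10 | tert-butyl 2-[5-(4-acetyl-5-formyl-1-tosylpyrrol-3-yl)oxazol-2-yl]pyrrole-1-carboxylate | CC(=O)c1c(C=O)n(S(=O)(=O)c2ccc(C)cc2)cc1-c1cnc(-c2cccn2C(=O)OC(C)(C)C)o1
F13 | step 10 | tert-butyl 2-[5-[4-acetyl-5-(2,2-dibromovinyl)-1-tosylpyrrol-3-yl]oxazol-2-yl]pyrrole-1-carboxylate | CC(=O)c1c(C=C(Br)Br)n(S(=O)(=O)c2ccc(C)cc2)cc1-c1cnc(-c2cccn2C(=O)OC(C)(C)C)o1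
F14 | step 13 | tert-butyl 2-bromo-5-[5-(6-bromo-4-methoxy-1-tosylindol-3-yl)oxazol-2-yl]pyrrole-1-carboxylate | COc1cc(Br)cc2c1c(-c1cnc(-c3ccc(Br)n3C(=O)OC(C)(C)C)o1)cn2S(=O)(=O)c1ccc(C)cc1
A1 | alternative 1 | 6-bromo-3-[2-(5-bromo-1-tosylpyrrol-2-yl)oxazol-5-yl]-4-methoxy-1-tosylindole | COc1cc(Br)cc2c1c(-c1cnc(-c3ccc(Br)n3S(=O)(=O)c3ccc(C)cc3)o1)cn2S(=O)(=O)c1ccc(C)cc1
A2 | alternative 1 | 6-bromo-4-methoxy-1-tosylindole-3-carbaldehyde | COc1cc(Br)cc2c1c(C=O)cn2S(=O)(=O)c1ccc(C)cc1
A3 | alternative 1 | methyl 5-bromo-1-tosyl-N-(tosylmethyl)pyrrole-2-carbimidothioate | CSC(=NCS(=O)(=O)c1ccc(C)cc1)c1ccc(Br)n1S(=O)(=O)c1ccc(C)cc1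
A4 | alternative 2 | 3-[2-(5-bromo-1-tosylpyrrol-2-yl)oxazol-5-yl]-1-tosyl-6-(triisopropylsiloxy)indol-4-ol | Oc1cc(O[Si](C(C)C)(C(C)C)C(C)C)cc2c1c(-c1cnc(-c3ccc(Br)n3S(=O)(=O)c3ccc(C)cc3)o1)cn2S(=O)(=O)c1ccc(C)cc1
A5 | alternative 2 | 1-[4-[2-(5-bromo-1-tosylpyrrol-2-yl)oxazol-5-yl]-1-tosylpyrrol-2-yl]-2-diazoethanone | [N-]=[N+]=CC(=O)c1cc(-c2cnc(-c3ccc(Br)n3S(=O)(=O)c3ccc(C)cc3)o2)cn1S(=O)(=O)c1ccc(C)cc1
A6 | alternative 2 | (triisopropylsiloxy)acetylene | C#CO[Si](C(C)C)(C(C)C)C(C)C
A7 | alternative 3 | tert-butyl 6-bromo-3-[2-(5-bromo-1-tosylpyrrol-2-yl)oxazol-5-yl]-4-methoxyindole-1-carboxylate | COc1cc(Br)cc2c1c(-c1cnc(-c3ccc(Br)n3S(=O)(=O)c3ccc(C)cc3)o1)cn2C(=O)OC(C)(C)C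
A8 | alternative 3 | tert-butyl N-(5-bromo-2-iodo-3-methoxyphenyl)carbamate | COc1cc(Br)cc(NC(=O)OC(C)(C)C)c1I
A9 | alternative 3 | 1-[2-(5-bromo-1-tosylpyrrol-2-yl)oxazol-5-yl]-2-chloroethanone | O=C(CCl)c1cnc(-c2ccc(Br)n2S(=O)(=O)c2ccc(C)cc2)o1
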